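**Plan**

- Retrosynthesis: the three phenols are masked as benzyl ethers. The C3–C1′ bond of the 8-chloroisoflavone unit is cut first (Suzuki coupling of aryl boronate 15 with 3-iodochromone 20). Next come the C3–C1′ bond and the O1–C2/C2–C3 atoms of the pyranone of the 8-aryloxy unit (Suzuki coupling, enaminone/iodine cyclisation). Last are the C4a–C8a and C5–C6 bonds of its ring A.
- Enabling feature: ring A of the 8-aryloxy isoflavone carries oxygen on three adjacent carbons, C8a, C8 (the diaryl ether) and C7, beside the acyl-bearing C4a, while C5 and C6 are plain CH. A 2-aryloxy-1-methoxy-1,3-bis(silyloxy)butadiene and a terminal ynone deliver exactly this pattern, so the crowded ether oxygen is attached to an sp3 carbon before the ring exists.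
- Forward: 4-bromophenol is O-alkylated and turned into the diene; ring A arises by cycloaddition and aromatisation; ring C (pyranone) and then ring B are added; the bromide becomes a boronate and is joined to the chlorinated iodochromone (four steps from 2-chlororesorcinol); global debenzylation finishes.
- Stereochemistry: the target has no stereocentre and no stereogenic double bond; the enaminone geometry and the ketal carbon of the cycloadduct are transient.

Key step: step 4

Remark: benzyl ethers are chosen because BCl3 removes them without touching the aryl chloride or the chromone double bonds. The bromine para to the ether oxygen is the handle for the second isoflavone unit.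

**Route**

Step 1
Reactants: 1 4-bromophenol; 2 methyl 2-chloro-3-oxobutanoate
Product: 3 methyl 2-(4-bromophenoxy)-3-oxobutanoate (racemic)
Conditions: K2CO3, acetone, reflux
Reagents that add atoms: none
Why: Williamson-type SN2 etherification in which the phenoxide displaces chloride from the doubly activated α-carbon of the β-keto ester, the usual entry to 2-aryloxyacetoacetates.

Step 2
Reactants: 3 methyl 2-(4-bromophenoxy)-3-oxobutanoate
Product: 4 methyl 2-(4-bromophenoxy)-3-(trimethylsilyloxy)but-2-enoate (E/Z mixture)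
Conditions: Me3SiCl, Et3N, toluene, 20 °C
Reagents that add atoms: chlorotrimethylsilane, C[Si](C)(C)Cl
Why: Silyl enol ether formation by amine-mediated enolisation and O-silylation of the ketone oxygen, as in the first stage of the preparation of Chan-type dienes.

Step 3
Reactants: 4 methyl 2-(4-bromophenoxy)-3-(trimethylsilyloxy)but-2-enoate
Product: 6 2-(4-bromophenoxy)-1-methoxy-1,3-bis(trimethylsilyloxy)buta-1,3-diene (mixture of ketene acetal geometries, used crude), via lithium dienolate 5 (not isolated)
Conditions: LiN(i-Pr)2 (LDA), THF, −78 °C; then Me3SiCl, −78 → 20 °C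
Reagents that add atoms: chlorotrimethylsilane, C[Si](C)(C)Cl
Why: Kinetic γ-deprotonation of the vinylogous ester and O-silylation of the dienolate (Chan diene synthesis) should give the bis(silyloxy)diene, and the amide base at −78 °C should leave the aryl bromide untouched.

Step 4
Reactants: 6 2-(4-bromophenoxy)-1-methoxy-1,3-bis(trimethylsilyloxy)buta-1,3-diene; 7 3-butyn-2-one
Product: 9 1-[3-(4-bromophenoxy)-2,4-dihydroxyphenyl]ethanone, via cyclohexadiene cycloadduct 8 (not isolated)
Conditions: toluene, −78 → 50 °C; then 1 M HCl (aq), THF, 20 °C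
Reagents that add atoms: none
Why: This is a Diels–Alder benzannulation of a 1-alkoxy-1,3-bis(silyloxy)butadiene with an acetylenic ketone, the closest known type being the cycloaddition of 2-substituted Chan dienes with propiolates, ynones and acetylenedicarboxylates to give resorcinol derivatives. The diene HOMO has its largest coefficient at the unsubstituted CH2 terminus (pushed by the oxygens on C1 and C3) and the ynone LUMO at the β-carbon, so a strongly asynchronous [4+2] cycloaddition joins CH2 to the alkyne CH and the ketene acetal carbon to the acyl-bearing carbon to give cyclohexa-1,4-diene 8; in the stepwise limit this is a Mukaiyama–Michael addition followed by 6-exo-trig attack of the allenolate α-carbon on the silyl oxocarbenium carbon. The carbocycle therefore closes by intermolecular [4π+2π] cycloaddition, and both new σ-bonds (C4a–C8a and C5–C6 in isoflavone numbering) form in the same operation. Aqueous acid cleaves both silyl ethers, the mixed ketal collapses with loss of methanol and the dienone tautomerises to the arene, so no stereocentre survives and none needs control. The step needs regioselectivity, secured by the matched polarisation of the partners (acetyl ends up ortho to the hydroxyl derived from the ketene acetal), and chemoselectivity for the alkyne over the ketone carbonyl, favoured by thermal conditions without a Lewis acid. The aryl bromide and the diaryl ether oxygen, already in place on the diene, are spectators.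

Step 5
Reactants: 9 1-[3-(4-bromophenoxy)-2,4-dihydroxyphenyl]ethanone
Product: 10 1-[4-(benzyloxy)-3-(4-bromophenoxy)-2-hydroxyphenyl]ethanone
Conditions: BnBr (1.05 equiv), K2CO3, acetone, reflux
Reagents that add atoms: benzyl bromide, BrCc1ccccc1
Why: Williamson etherification selective for the 4-hydroxyl, because the 2-hydroxyl is hydrogen-bonded to the acetyl carbonyl and far less nucleophilic, as in resacetophenone itself.

Step 6
Reactants: 10 1-[4-(benzyloxy)-3-(4-bromophenoxy)-2-hydroxyphenyl]ethanone
Product: 11 (E)-1-[4-(benzyloxy)-3-(4-bromophenoxy)-2-hydroxyphenyl]-3-(dimethylamino)prop-2-en-1-one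
Conditions: Me2NCH(OMe)2, toluene, 95 °C
Reagents that add atoms: N,N-dimethylformamide dimethyl acetal, COC(OC)N(C)C
Why: Enaminone formation by condensation of the methyl ketone with the amide acetal, driven by loss of methanol, with the chelated phenol left free for ring closure.

Step 7
Reactants: 11 (E)-1-[4-(benzyloxy)-3-(4-bromophenoxy)-2-hydroxyphenyl]-3-(dimethylamino)prop-2-en-1-one
Product: 12 7-(benzyloxy)-8-(4-bromophenoxy)-3-iodo-4H-chromen-4-one
Conditions: I2, pyridine, CHCl3, 20 °C
Reagents that add atoms: iodine, II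
Why: Iodine-mediated cyclisation of a 2-hydroxyaryl enaminone (Gammill 3-iodochromone synthesis), in which α-iodination, attack of the phenol oxygen on the iminium carbon and loss of dimethylamine build the pyranone ring.

Step 8
Reactants: 12 7-(benzyloxy)-8-(4-bromophenoxy)-3-iodo-4H-chromen-4-one; 13 4-(benzyloxy)phenylboronic acid
Product: 14 7-(benzyloxy)-3-[4-(benzyloxy)phenyl]-8-(4-bromophenoxy)-4H-chromen-4-one
Conditions: Pd(PPh3)4 (3 mol %), Na2CO3 (aq), DME, 60 °C
Reagents that add atoms: none
Why: Suzuki–Miyaura coupling in which zerovalent palladium should insert into the C–I bond of the electron-poor iodoenone much faster than into the C–Br bond of the electron-rich aryl ether, so the bromide is kept for step 9.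

Step 9
Reactants: 14 7-(benzyloxy)-3-[4-(benzyloxy)phenyl]-8-(4-bromophenoxy)-4H-chromen-4-one
Product: 15 7-(benzyloxy)-3-[4-(benzyloxy)phenyl]-8-[4-(4,4,5,5-tetramethyl-1,3,2-dioxaborolan-2-yl)phenoxy]-4H-chromen-4-one
Conditions: B2pin2, Pd(dppf)Cl2 (5 mol %), KOAc, 1,4-dioxane, 90 °C
Reagents that add atoms: bis(pinacolato)diboron, CC1(C)OB(OC1(C)C)B1OC(C)(C)C(C)(C)O1
Why: Miyaura borylation of the aryl bromide, with KOAc as a base mild enough to spare the pyranone ring and the benzyl ethers.

Step 10
Reactants: 16 2-chlorobenzene-1,3-diol (2-chlororesorcinol)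
Product: 17 1-(3-chloro-2,4-dihydroxyphenyl)ethanone
Conditions: AcOH, ZnCl2, 140 °C
Reagents that add atoms: acetic acid, CC(=O)O
Why: Nencki reaction (Friedel–Crafts C-acylation of a resorcinol with acetic acid and ZnCl2), where the only activated positions, C4 and C6, are equivalent, so a single ketone should form.

Step 11
Reactants: 17 1-(3-chloro-2,4-dihydroxyphenyl)ethanone
Product: 18 1-[4-(benzyloxy)-3-chloro-2-hydroxyphenyl]ethanone
Conditions: BnBr (1.05 equiv), K2CO3, acetone, reflux
Reagents that add atoms: benzyl bromide, BrCc1ccccc1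
Why: Williamson etherification, again selective for the non-chelated and more acidic 4-hydroxyl.

Step 12
Reactants: 18 1-[4-(benzyloxy)-3-chloro-2-hydroxyphenyl]ethanone
Product: 19 (E)-1-[4-(benzyloxy)-3-chloro-2-hydroxyphenyl]-3-(dimethylamino)prop-2-en-1-one
Conditions: Me2NCH(OMe)2, toluene, 95 °C
Reagents that add atoms: N,N-dimethylformamide dimethyl acetal, COC(OC)N(C)C
Why: Enaminone formation by amide acetal condensation at the acetyl methyl group, as in step 6.

Step 13
Reactants: 19 (E)-1-[4-(benzyloxy)-3-chloro-2-hydroxyphenyl]-3-(dimethylamino)prop-2-en-1-one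
Product: 20 7-(benzyloxy)-8-chloro-3-iodo-4H-chromen-4-one
Conditions: I2, pyridine, CHCl3, 20 °C
Reagents that add atoms: iodine, II
Why: Iodine-mediated enaminone cyclisation to the 3-iodochromone as in step 7, with the aryl chloride inert to electrophilic iodine under these conditions.

Step 14
Reactants: 15 7-(benzyloxy)-3-[4-(benzyloxy)phenyl]-8-[4-(4,4,5,5-tetramethyl-1,3,2-dioxaborolan-2-yl)phenoxy]-4H-chromen-4-one; 20 7-(benzyloxy)-8-chloro-3-iodo-4H-chromen-4-one
Product: 21 7-(benzyloxy)-3-[4-({7-(benzyloxy)-3-[4-(benzyloxy)phenyl]-4-oxo-4H-chromen-8-yl}oxy)phenyl]-8-chloro-4H-chromen-4-one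
Conditions: Pd(PPh3)4 (5 mol %), Na2CO3 (aq), DME, 80 °C
Reagents that add atoms: none
Why: Suzuki–Miyaura coupling of the aryl pinacol boronate with the 3-iodochromone, using a triphenylphosphine catalyst that should not insert into the electron-rich aryl C–Cl bond.

Step 15
Reactants: 21 7-(benzyloxy)-3-[4-({7-(benzyloxy)-3-[4-(benzyloxy)phenyl]-4-oxo-4H-chromen-8-yl}oxy)phenyl]-8-chloro-4H-chromen-4-one
Product: 22 Bisoflavolin J, 8-chloro-7-hydroxy-3-(4-{[7-hydroxy-3-(4-hydroxyphenyl)-4-oxo-4H-chromen-8-yl]oxy}phenyl)-4H-chromen-4-one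
Conditions: BCl3, C6HMe5, CH2Cl2, −78 → 0 °C; then MeOH, aq. work-up
Reagents that add atoms: none
Why: Lewis acid debenzylation of the three aryl benzyl ethers with pentamethylbenzene as benzyl cation scavenger, chosen over hydrogenolysis because it should leave the C–Cl bond, the chromone C2=C3 bonds and the diaryl ether intact.

**Compound list**

1 | 4-bromophenol | Oc1ccc(Br)cc1 | starting material
2 | methyl 2-chloro-3-oxobutanoate (methyl 2-chloroacetoacetate) | COC(=O)C(Cl)C(C)=O | starting material
3 | methyl 2-(4-bromophenoxy)-3-oxobutanoate | COC(=O)C(Oc1ccc(Br)cc1)C(C)=O | intermediate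
4 | methyl 2-(4-bromophenoxy)-3-(trimethylsilyloxy)but-2-enoate | COC(=O)C(Oc1ccc(Br)cc1)=C(C)O[Si](C)(C)C | intermediate
5 | lithium dienolate of 4 (lithium 2-(4-bromophenoxy)-1-methoxy-3-(trimethylsilyloxy)buta-1,3-dien-1-olate) | [Li+].COC([O-])=C(Oc1ccc(Br)cc1)C(=C)O[Si](C)(C)C | intermediate
6 | 2-(4-bromophenoxy)-1-methoxy-1,3-bis(trimethylsilyloxy)buta-1,3-diene | COC(O[Si](C)(C)C)=C(Oc1ccc(Br)cc1)C(=C)O[Si](C)(C)C | intermediate
7 | 3-butyn-2-one | CC(=O)C#C | starting material
8 | 1-[5-(4-bromophenoxy)-6-methoxy-4,6-bis(trimethylsilyloxy)cyclohexa-1,4-dien-1-yl]ethanone (cycloadduct, racemic) | COC1(O[Si](C)(C)C)C(C(C)=O)=CCC(O[Si](C)(C)C)=C1Oc1ccc(Br)cc1 | intermediate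
9 | 1-[3-(4-bromophenoxy)-2,4-dihydroxyphenyl]ethanone | CC(=O)c1ccc(O)c(Oc2ccc(Br)cc2)c1O | intermediate
10 | 1-[4-(benzyloxy)-3-(4-bromophenoxy)-2-hydroxyphenyl]ethanone | CC(=O)c1ccc(OCc2ccccc2)c(Oc2ccc(Br)cc2)c1O | intermediate
11 | (E)-1-[4-(benzyloxy)-3-(4-bromophenoxy)-2-hydroxyphenyl]-3-(dimethylamino)prop-2-en-1-one | CN(C)/C=C/C(=O)c1ccc(OCc2ccccc2)c(Oc2ccc(Br)cc2)c1O | intermediate
12 | 7-(benzyloxy)-8-(4-bromophenoxy)-3-iodo-4H-chromen-4-one | O=c1c(I)coc2c(Oc3ccc(Br)cc3)c(OCc3ccccc3)ccc12 | intermediate
13 | 4-(benzyloxy)phenylboronic acid | OB(O)c1ccc(OCc2ccccc2)cc1 | starting material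
14 | 7-(benzyloxy)-3-[4-(benzyloxy)phenyl]-8-(4-bromophenoxy)-4H-chromen-4-one | O=c1c(-c2ccc(OCc3ccccc3)cc2)coc2c(Oc3ccc(Br)cc3)c(OCc3ccccc3)ccc12 | intermediate
15 | 7-(benzyloxy)-3-[4-(benzyloxy)phenyl]-8-[4-(4,4,5,5-tetramethyl-1,3,2-dioxaborolan-2-yl)phenoxy]-4H-chromen-4-one | O=c1c(-c2ccc(OCc3ccccc3)cc2)coc2c(Oc3ccc(B4OC(C)(C)C(C)(C)O4)cc3)c(OCc3ccccc3)ccc12 | intermediate
16 | 2-chlorobenzene-1,3-diol (2-chlororesorcinol) | Oc1cccc(O)c1Cl | starting material
17 | 1-(3-chloro-2,4-dihydroxyphenyl)ethanone | CC(=O)c1ccc(O)c(Cl)c1O | intermediate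
18 | 1-[4-(benzyloxy)-3-chloro-2-hydroxyphenyl]ethanone | CC(=O)c1ccc(OCc2ccccc2)c(Cl)c1O | intermediate
19 | (E)-1-[4-(benzyloxy)-3-chloro-2-hydroxyphenyl]-3-(dimethylamino)prop-2-en-1-one | CN(C)/C=C/C(=O)c1ccc(OCc2ccccc2)c(Cl)c1O | intermediate
20 | 7-(benzyloxy)-8-chloro-3-iodo-4H-chromen-4-one | O=c1c(I)coc2c(Cl)c(OCc3ccccc3)ccc12 | intermediate
21 | 7-(benzyloxy)-3-[4-({7-(benzyloxy)-3-[4-(benzyloxy)phenyl]-4-oxo-4H-chromen-8-yl}oxy)phenyl]-8-chloro-4H-chromen-4-one | O=c1c(-c2ccc(Oc3c(OCc4ccccc4)ccc4c(=O)c(-c5ccc(OCc6ccccc6)cc5)coc34)cc2)coc2c(Cl)c(OCc3ccccc3)ccc12 | intermediate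
22 | Bisoflavolin J | O=c1c(-c2ccc(Oc3c(O)ccc4c(=O)c(-c5ccc(O)cc5)coc34)cc2)coc2c(Cl)c(O)ccc12 | target

**Step count**

Total: 15 steps. Longest linear sequence: 11 steps (steps 1–9, 14, 15); the chlorinated iodochromone branch (steps 10–13) is 4 steps.

**Steps most likely to fail**

1. Step 4. The crowded 2-aryloxy diene may be protodesilylated before it reacts, the addition may stop at the open-chain Michael stage, or bond formation may take the other orientation. The fallback gives up the benzannulation and makes the hindered ether on a preformed arene. It replaces steps 1 to 4, so it does not branch from a numbered compound but from commercial 2,6-dimethoxyphenol (COc1cccc(OC)c1O) and 1-bromo-4-iodobenzene (Brc1ccc(I)cc1), and it comes back to the route at compound 9. Ullmann ether synthesis at the iodide (CuI, picolinic acid, K3PO4, DMSO, 90 °C; conditions suited to di-ortho-substituted phenols) should give 2-(4-bromophenoxy)-1,3-dimethoxybenzene F1. Friedel–Crafts acetylation (AcCl, AlCl3, CH2Cl2, 0 °C) at C4, ortho and para to the two methoxy groups of the more electron-rich ring, should give 1-[3-(4-bromophenoxy)-2,4-dimethoxyphenyl]ethanone F2. BBr3 in CH2Cl2 (−78 → 20 °C) then cleaves both methyl ethers, leaving the diaryl ether, to give 9. This also removes the dependence on the moisture-sensitive diene of step 3.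

2. Step 8. Palladium may also insert into the aryl C–Br bond, leading to double arylation or oligomers. The fallback builds ring B without palladium; it sets out from compound 10 and comes back at compound 14. Claisen–Schmidt condensation of 10 with 4-(benzyloxy)benzaldehyde (O=Cc1ccc(OCc2ccccc2)cc1; KOH, EtOH, 20 °C) should give (E)-1-[4-(benzyloxy)-3-(4-bromophenoxy)-2-hydroxyphenyl]-3-[4-(benzyloxy)phenyl]prop-2-en-1-one F3. Oxidative 1,2-aryl migration with Tl(NO3)3·3H2O in MeOH/HC(OMe)3 at 20 °C (the classical chalcone-to-isoflavone rearrangement, helped by the electron-rich 4-benzyloxyphenyl group) should give 1-[4-(benzyloxy)-3-(4-bromophenoxy)-2-hydroxyphenyl]-2-[4-(benzyloxy)phenyl]-3,3-dimethoxypropan-1-one F4. Brief heating with HCl in MeOH closes the pyranone ring to 14.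

3. Step 1. The chloro keto ester may be enolised by the base instead of substituted, chlorine may be transferred to the phenoxide, or the product may undergo retro-Claisen deacetylation. The fallback forms the C–O bond by carbenoid O–H insertion; it sets out from compound 1 and comes back at compound 3. Diazo transfer to methyl acetoacetate (COC(=O)CC(C)=O) with 4-acetamidobenzenesulfonyl azide and Et3N in MeCN gives methyl 2-diazo-3-oxobutanoate F5. Slow addition of F5 to 1 with Rh2(OAc)4 (1 mol %) in refluxing CH2Cl2 should give 3 with loss of nitrogen.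

**Further compounds**

F1 | step 4 | 2-(4-bromophenoxy)-1,3-dimethoxybenzene | COc1cccc(OC)c1Oc1ccc(Br)cc1
F2 | step 4 | 1-[3-(4-bromophenoxy)-2,4-dimethoxyphenyl]ethanone | CC(=O)c1ccc(OC)c(Oc2ccc(Br)cc2)c1OC
F3 | step 8 | (E)-1-[4-(benzyloxy)-3-(4-bromophenoxy)-2-hydroxyphenyl]-3-[4-(benzyloxy)phenyl]prop-2-en-1-one | O=C(/C=C/c1ccc(OCc2ccccc2)cc1)c1ccc(OCc2ccccc2)c(Oc2ccc(Br)cc2)c1O
F4 | step 8 | 1-[4-(benzyloxy)-3-(4-bromophenoxy)-2-hydroxyphenyl]-2-[4-(benzyloxy)phenyl]-3,3-dimethoxypropan-1-one | COC(OC)C(c1ccc(OCc2ccccc2)cc1)C(=O)c1ccc(OCc2ccccc2)c(Oc2ccc(Br)cc2)c1O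
F5 | step 1 | methyl 2-diazo-3-oxobutanoate | COC(=O)C(=[N+]=[N-])C(C)=O
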